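The readings were computed with constants of no real substance, and the scatter is random.

0.0266 M of partner opened the meeting: less than the 0.0560 M of substrate plus protic impurity charged in each of the flasks eta, gamma, theta and alpha, which differ in what goes in when.

| flask | substrate | partner | protic impurity | remark | time |
|---|---|---|---|---|---|
| green | 0.028 M | 0.95 equiv | 0.028 M | run made earlier |  |
| violet | 0.019 M | 0.95 equiv | 0.028 M | run made earlier |  |
| ochre | 0.042 M | 0.95 equiv | 0.028 M | run made earlier |  |
| amber | 0.028 M | 0.95 equiv | 0.056 M | run made earlier |  |
| eta | 0.028 M (fed, over 2.5 d) | 0.950 equiv | 0.0280 M | all else is in the flask from the start; the feed brings no volume worth counting | 6.0 d |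
| gamma | 0.028 M | 0.950 equiv | 0.0280 M | everything together at the start | 6.0 d |
| theta | 0.028 M | 0.950 equiv (fed, over 15 h) | 0.0280 M | all else is in the flask from the start; the feed brings no volume worth counting | 6.0 d |
| alpha | 0.028 M | 0.950 equiv (fed, over 2.5 d) | 0.0280 M | all else is in the flask from the start; the feed brings no volume worth counting | 6.0 d |

- the best flask by amount of target, in percent of the substrate charged; "all alike" if 1.5 percentage points covers them all (eta / gamma / theta / alpha / all alike)
- amount of target at the end, in percent of the substrate charged, eta
- amount of target at the end, in percent of the substrate charged, gamma
- amount of target at the end, in percent of the substrate charged, theta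
- amount of target at the end, in percent of the substrate charged, alpha

- green (time / d: target / %, substrate / %): 0.833: 22.0, 5.3; 2.00: 28.8, 0; 4.00: 32.0, 0; 6.00: 30.1, 1.1
- violet (time / d: target / %, substrate / %): 0.417: 8.3, 25.5; 1.25: 21.1, 2.4; 2.50: 26.5, 0.5; 4.00: 26.7, 0
- ochre (time / d: target / %, substrate / %): 0.833: 26.3, 3.6; 1.67: 34.0, 1.0; 2.50: 33.6, 0; 4.00: 33.8, 0
- amber (time / d: target / %, substrate / %): 0.833: 17.6, 5.9; 1.67: 20.6, 0; 2.50: 21.0, 0; 4.00: 21.4, 0

(each reading ± 1 percentage point)

- the numbers in the tables scatter with a standard deviation of 1 percentage point
- steps under discussion: partner + target -> over-reaction product; substrate -> intermediate; partner + intermediate -> target; 2 partner -> homo product; partner + protic impurity -> quenched reagent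

The analyst reported that substrate falls fast: in violet it stood at 25.5% by 0.417 d.

The kineticist, speaking as the author of this reckoning, called partner the limiting reagent and proposed counting what stays, not what forms. She assumed that intermediate and impurity react with partner with equal rate constants, that all substrate has become intermediate, and that partner goes to these two and nothing else until it is used up. Each then keeps the same fraction, so she defined the even-share fraction left as f = 1 − [partner]/([substrate] + [impurity]), all as charged. For green's charges and the four new flasks that gives 52.5%.

A sceptic demanded a test. For amber, f is 68.3%, so the share converted should be 0.667 of green's, and the late target readings of amber over green give 0.683. The kineticist committed to fractions left near f wherever substrate has become intermediate before partner meets it. That is a fraction left, not an amount of target.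

The forecast held that “quenching competes about equally with coupling”. It gave eta 14%, gamma 31%, theta 35% and alpha 37%, so best alpha.

Alpha came out best at 35.4%, with theta 33.9%, gamma 31.4%, and eta 20.6% against the forecast's 14%. In eta at 6.00 d, intermediate stood at 75.4% of the substrate charged and impurity at 36.7% of its own charge, on either side of f. In alpha at the same time the two stood at 55.9% and 58.5%, each a little above the 52.5% of f.

    partner + target → over-reaction product (k = 1.20 /M/h)
    substrate → intermediate (k = 0.140 /h)
    partner + intermediate → target (k = 1.70 /M/h)
    2 partner → homo product (k = 0.0460 /M/h)
    partner + protic impurity → quenched reagent (k = 1.50 /M/h)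

For the neighbour flask, alpha with 0.017 M of substrate, f gives 64.1%. The computed flask holds intermediate at 64.9%, impurity at 67.3% of its own charge, and target at 29.9%.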